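**Plan**
- Retrosynthesis: after the protecting groups, the interflavan bond C4(upper)–C8(lower) is cut first, giving an 8‑metallated epiafzelechin ether and a (2S)-flavanone whose C4–OH is later replaced by hydride. Ring C of the lower unit is then cut at C4–C4a and C2–C3 in one stroke.
- Enabling feature: in ring C of the lower (epiafzelechin) unit, O1 joins the phloroglucinol ring A (at C8a) to the benzylic C2. Ionising an acetal at C2 gives the cationic 2‑oxadiene C4a=C8a–O1=C2, whose two ends are the atoms that must bond to the C3–C4 unit.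
- Because C3 carries oxygen, that two‑carbon unit is glycolaldehyde as its symmetric (Z)-enediol bis‑silyl ether. The extra oxygen at C4 is a helper, removed by ionic hydrogenation.
- Forward order: lower ring C by [4+2] on 3,5‑bis(benzyloxy)phenol, C4 deoxygenation, C8 bromination; upper flavanone by asymmetric 1,4‑arylation of a chromone; union by aryl‑cerium addition to the C4 ketone, ionic reduction, desilylation, hydrogenolysis.
- Stereochemistry: lower C2 from a chiral counter‑anion and C3 from the endo, cis‑selective addition (2R,3R); upper C2 (S) from a chiral rhodium catalyst; upper C4 (S) from axial hydride delivery to the C4 cation, which leaves the lower unit equatorial and cis to the 2‑aryl group.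

Key step: step 4

Assumption: the sense of induction of the chiral catalyst in step 8 is assigned by analogy, and the catalyst antipode is used if a first run shows the opposite sense; in step 4 the sense is not assigned in advance but read from a first run; compounds 1, 3, 6, 12 and 14 are taken as catalogue materials.

**Step 1**
Reactants: 1 4-(benzyloxy)benzaldehyde
Product: 2 1-(benzyloxy)-4-(dimethoxymethyl)benzene
Conditions: HC(OMe)3, MeOH, p-TsOH·H2O (cat.), rt; then Et3N
Reagents that add atoms: trimethyl orthoformate, COC(OC)OC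
Why: acid‑catalysed acetalisation, with the orthoester consuming the water formed (standard dimethyl acetal formation).

**Step 2**
Reactants: 2 1-(benzyloxy)-4-(dimethoxymethyl)benzene; 3 3,5-bis(benzyloxy)phenol
Product: 5 1,3-bis(benzyloxy)-5-{[4-(benzyloxy)phenyl](methoxy)methoxy}benzene (racemic mixed acetal), via chloro ether 4 (not isolated)
Conditions: AcCl, ZnBr2 (cat.), CH2Cl2, 0 °C to rt; then 3, iPr2NEt, 0 °C to rt; chromatography on Et3N‑deactivated silica
Reagents that add atoms: acetyl chloride, CC(=O)Cl (its chlorine stands only in intermediate 4)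
Why: acetal/acyl chloride exchange gives the ionisable α‑chloro ether, which O‑alkylates the phenol under amine base as in a methoxymethyl ether formation; the basic medium should keep the mixed acetal from rearranging to a C‑benzylated phenol, and its stereocentre is erased in step 4.

**Step 3**
Reactants: 6 (tert-butyldimethylsilyloxy)acetaldehyde
Product: 7 (Z)-1,2-bis[(tert-butyldimethylsilyl)oxy]ethene
Conditions: TBSOTf, Et3N, CH2Cl2, 0 °C to rt; distillation
Reagents that add atoms: tert-butyldimethylsilyl trifluoromethanesulfonate, CC(C)(C)[Si](C)(C)OS(=O)(=O)C(F)(F)F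
Why: soft enolisation and O‑silylation of an α‑oxygenated aldehyde (silyl enol ether formation), for which the (Z)-isomer is expected to predominate; the product is a symmetric enediol ether, so either carbon can become C3.

**Step 4**
Reactants: 5 mixed acetal; 7 (Z)-1,2-bis[(tert-butyldimethylsilyl)oxy]ethene
Product: 9 (2R,3S,4R)-5,7-bis(benzyloxy)-2-[4-(benzyloxy)phenyl]-3,4-bis[(tert-butyldimethylsilyl)oxy]chromane (all‑cis), via oxocarbenium ion 8 (not isolated)
Conditions: 7 (2.5 equiv), chiral imidodiphosphorimidate Brønsted acid (BINOL‑derived, 3,3′-diaryl, N‑triflyl; 3 mol%; the enantiomer that gives 9), toluene, −78 to −60 °C; Et3N quench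
Reagents that add atoms: none
Why: Proposed new method: the chiral acid, silylated in situ by 7, removes methoxide from 5 and leaves the O‑aryl oxocarbenium ion 8, a cationic 2‑oxadiene C4a=C8a–O1=C2, as a contact ion pair with the chiral anion; one carbon of the enediol ether 7 attacks C2 (becoming C3) and the silyloxycarbenium ion left at C4 is trapped at once by the ortho carbon C4a of the phloroglucinol ring, so that C2–C3 and C4–C4a form in one asynchronous inverse‑electron‑demand [4+2] event. The closest known reaction types are the Lewis‑acid‑promoted oxa‑Povarov reaction of aryl oxocarbenium ions with alkenes (racemic) and the enantioselective addition of enol silanes to oxocarbenium ions from O,O‑acetals under chiral counter‑anion (silylium) catalysis. Ring C closes as the six‑membered ring of a formal hetero‑Diels–Alder reaction, its second bond by a 6‑exo‑trig Friedel–Crafts attack of C4a on the C4=O(+) carbon. C2 is set by the chiral anion, which screens one face of the planar (E)-oxocarbenium ion; C3 follows from the endo approach in which both silyloxy groups of the (Z)-alkene lie under the oxadiene (the usual 2,4‑cis preference of Povarov‑type additions), which places H‑2 and H‑3 cis; C4 comes out cis to C3 because the (Z)-geometry is kept, and a C4 epimer would converge in step 5. The step needs ionisation by loss of methoxide (the more basic oxygen) and not of the aryloxide, and ring closure ahead of intermolecular arylation; the symmetric 3,5‑bis(benzyloxy)phenyl ring secures this with two equivalent, strongly activated ortho carbons held five atoms from the cationic centre, and the symmetry of 7 removes any regiochemical question.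

**Step 5**
Reactants: 9 all‑cis cycloadduct
Product: 10 (2R,3R)-5,7-bis(benzyloxy)-2-[4-(benzyloxy)phenyl]-3-[(tert-butyldimethylsilyl)oxy]chromane (5,7,4′-tri-O-benzyl-3-O-silyl-epiafzelechin)
Conditions: Et3SiH (3 equiv), TMSOTf (0.2 equiv), CH2Cl2, −78 °C; NaHCO3 quench
Reagents that add atoms: none
Why: ionic hydrogenation: the C4–OSi bond ionises to a benzylic cation stabilised by the three ring‑A oxygens (5‑OBn, 7‑OBn, O1) and takes hydride from the silane, while the non‑benzylic 3‑silyl ether and the C2 and C3 centres should stay untouched.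

**Step 6**
Reactants: 10 tri-O-benzyl-3-O-silyl-epiafzelechin
Product: 11 (2R,3R)-5,7-bis(benzyloxy)-2-[4-(benzyloxy)phenyl]-8-bromo-3-[(tert-butyldimethylsilyl)oxy]chromane
Conditions: NBS (1.0 equiv), CH2Cl2, −78 to 0 °C
Reagents that add atoms: N-bromosuccinimide, O=C1CCC(=O)N1Br
Why: electrophilic aromatic bromination, expected at C8 (between 7‑OBn and the ring oxygen) and not at the more hindered C6 (between two benzyloxy groups), as is usual for benzylated flavan‑3‑ols; ring B is far less activated.

**Step 7**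
Reactants: 12 7-hydroxy-4H-chromen-4-one
Product: 13 7-(benzyloxy)-4H-chromen-4-one
Conditions: BnBr, K2CO3, DMF, rt
Reagents that add atoms: benzyl bromide, BrCc1ccccc1
Why: Williamson etherification of the acidic 7‑hydroxyl group.

**Step 8**
Reactants: 13 7-(benzyloxy)-4H-chromen-4-one; 14 [4-(benzyloxy)phenyl]boronic acid
Product: 15 (2S)-7-(benzyloxy)-2-[4-(benzyloxy)phenyl]chroman-4-one
Conditions: [Rh(OH)(cod)]2 (2.5 mol%), (S)-6,6′-dimethoxy-2,2′-bis[bis(3,4,5-trifluorophenyl)phosphino]biphenyl (5.5 mol%), CH2Cl2–H2O, rt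
Reagents that add atoms: none
Why: Hayashi–Miyaura asymmetric 1,4‑addition of the aryl‑rhodium species to the chromone C2=C3 bond, the chiral bisphosphine selecting the face and setting C2 (S); the base‑free medium should avoid retro‑oxa‑Michael opening of the flavanone.

**Step 9**
Reactants: 11 8-bromide; 15 (2S)-flavanone
Product: 18 (2S)-7-(benzyloxy)-2-[4-(benzyloxy)phenyl]-4-{(2R,3R)-5,7-bis(benzyloxy)-2-[4-(benzyloxy)phenyl]-3-[(tert-butyldimethylsilyl)oxy]chroman-8-yl}chroman-4-ol (either C4 epimer), via aryllithium 16 (not isolated), via arylcerium dichloride 17 (not isolated)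
Conditions: t-BuLi (2.1 equiv), THF, −78 °C; CeCl3 (anhydrous), −78 °C; then 15, −78 to −30 °C; aq. NH4Cl
Reagents that add atoms: tert-butyllithium, [Li]C(C)(C)C (lithium only in 16); cerium trichloride, Cl[Ce](Cl)Cl (cerium and chlorine only in 17)
Why: bromine–lithium exchange and transmetalation give a weakly basic, oxophilic aryl‑cerium reagent that should add to the C4 carbonyl instead of enolising it (enolisation would open the flavanone to a chalcone and erase C2); the carbinol configuration is irrelevant because step 10 planarises this carbon.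

**Step 10**
Reactants: 18 tertiary carbinol
Product: 19 (2R,3R)-5,7-bis(benzyloxy)-2-[4-(benzyloxy)phenyl]-8-{(2S,4S)-7-(benzyloxy)-2-[4-(benzyloxy)phenyl]chroman-4-yl}-3-[(tert-butyldimethylsilyl)oxy]chromane (2,4‑cis upper unit)
Conditions: Et3SiH (5 equiv), CF3CO2H (10 equiv), CH2Cl2, −40 to 0 °C
Reagents that add atoms: none
Why: ionic hydrogenation of the tertiary, doubly benzylic alcohol: the C4 cation (stabilised by the para 7‑OBn group) should take hydride axially on the face syn to H‑2 through a chair‑like transition state with the 2‑aryl group equatorial, which leaves the lower unit equatorial and cis to the 2‑aryl group, i.e. (4S).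

**Step 11**
Reactants: 19 silyl ether
Product: 20 (2R,3R)-5,7-bis(benzyloxy)-2-[4-(benzyloxy)phenyl]-8-{(2S,4S)-7-(benzyloxy)-2-[4-(benzyloxy)phenyl]chroman-4-yl}chroman-3-ol
Conditions: TBAF, THF, 0 °C to rt
Reagents that add atoms: none
Why: fluoride‑induced cleavage of the secondary silyl ether, carried out while all phenols are still benzylated so that no base‑sensitive free 4′-hydroxyflavan is exposed.

**Step 12**
Reactants: 20 penta-O-benzyl ether
Product: 21 target, (2R,3R)-8-[(2S,4S)-7-hydroxy-2-(4-hydroxyphenyl)chroman-4-yl]-2-(4-hydroxyphenyl)chromane-3,5,7-triol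
Conditions: H2 (1 atm), Pd(OH)2/C, THF–MeOH, rt
Reagents that add atoms: none
Why: catalytic hydrogenolysis of the five aryl benzyl ethers, the standard last step for benzylated oligoflavanoids; no stereocentre is involved.

**Compound list**
1 | 4-(benzyloxy)benzaldehyde | O=Cc1ccc(OCc2ccccc2)cc1 | starting material
2 | 1-(benzyloxy)-4-(dimethoxymethyl)benzene | COC(OC)c1ccc(OCc2ccccc2)cc1 | intermediate
3 | 3,5-bis(benzyloxy)phenol | Oc1cc(OCc2ccccc2)cc(OCc2ccccc2)c1 | starting material
4 | 1-(benzyloxy)-4-[chloro(methoxy)methyl]benzene (racemic) | COC(Cl)c1ccc(OCc2ccccc2)cc1 | intermediate (not isolated)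
5 | 1,3-bis(benzyloxy)-5-{[4-(benzyloxy)phenyl](methoxy)methoxy}benzene (racemic; centre erased in step 4) | COC(Oc1cc(OCc2ccccc2)cc(OCc2ccccc2)c1)c1ccc(OCc2ccccc2)cc1 | intermediate
6 | (tert-butyldimethylsilyloxy)acetaldehyde | CC(C)(C)[Si](C)(C)OCC=O | starting material
7 | (Z)-1,2-bis[(tert-butyldimethylsilyl)oxy]ethene | CC(C)(C)[Si](C)(C)O/C=C\O[Si](C)(C)C(C)(C)C | intermediate
8 | (E)-[3,5-bis(benzyloxy)phenyl][4-(benzyloxy)benzylidene]oxonium ion (ion pair with the catalyst anion) | c1c(OCc2ccccc2)cc(OCc2ccccc2)cc1/[O+]=C/c1ccc(OCc2ccccc2)cc1 | intermediate (not isolated)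
9 | (2R,3S,4R)-5,7-bis(benzyloxy)-2-[4-(benzyloxy)phenyl]-3,4-bis[(tert-butyldimethylsilyl)oxy]chromane (all‑cis) | c1c(OCc3ccccc3)cc(OCc3ccccc3)c2c1O[C@H](c1ccc(OCc3ccccc3)cc1)[C@H](O[Si](C)(C)C(C)(C)C)[C@@H]2O[Si](C)(C)C(C)(C)C | intermediate
10 | (2R,3R)-5,7-bis(benzyloxy)-2-[4-(benzyloxy)phenyl]-3-[(tert-butyldimethylsilyl)oxy]chromane | c1c(OCc3ccccc3)cc(OCc3ccccc3)c2c1O[C@H](c1ccc(OCc3ccccc3)cc1)[C@H](O[Si](C)(C)C(C)(C)C)C2 | intermediate
11 | (2R,3R)-5,7-bis(benzyloxy)-2-[4-(benzyloxy)phenyl]-8-bromo-3-[(tert-butyldimethylsilyl)oxy]chromane | Brc1c(OCc3ccccc3)cc(OCc3ccccc3)c2c1O[C@H](c1ccc(OCc3ccccc3)cc1)[C@H](O[Si](C)(C)C(C)(C)C)C2 | intermediate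
12 | 7-hydroxy-4H-chromen-4-one | O=c1ccoc2cc(O)ccc12 | starting material
13 | 7-(benzyloxy)-4H-chromen-4-one | O=c1ccoc2cc(OCc3ccccc3)ccc12 | intermediate
14 | [4-(benzyloxy)phenyl]boronic acid | OB(O)c1ccc(OCc2ccccc2)cc1 | starting material
15 | (2S)-7-(benzyloxy)-2-[4-(benzyloxy)phenyl]chroman-4-one | O=C1C[C@@H](c2ccc(OCc3ccccc3)cc2)Oc2cc(OCc3ccccc3)ccc12 | intermediate
16 | 8-lithio derivative of 10 | [Li]c1c(OCc3ccccc3)cc(OCc3ccccc3)c2c1O[C@H](c1ccc(OCc3ccccc3)cc1)[C@H](O[Si](C)(C)C(C)(C)C)C2 | intermediate (not isolated)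
17 | 8-(dichlorocerio) derivative of 10 | Cl[Ce](Cl)c1c(OCc3ccccc3)cc(OCc3ccccc3)c2c1O[C@H](c1ccc(OCc3ccccc3)cc1)[C@H](O[Si](C)(C)C(C)(C)C)C2 | intermediate (not isolated)
18 | (2S)-7-(benzyloxy)-2-[4-(benzyloxy)phenyl]-4-{(2R,3R)-5,7-bis(benzyloxy)-2-[4-(benzyloxy)phenyl]-3-[(tert-butyldimethylsilyl)oxy]chroman-8-yl}chroman-4-ol (carbinol centre left open, either epimer) | c1ccccc1COc1ccc([C@@H]2CC(O)(c3c(OCc4ccccc4)cc(OCc4ccccc4)c4c3O[C@H](c3ccc(OCc5ccccc5)cc3)[C@H](O[Si](C)(C)C(C)(C)C)C4)c3ccc(OCc4ccccc4)cc3O2)cc1 | intermediate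
19 | (2R,3R)-5,7-bis(benzyloxy)-2-[4-(benzyloxy)phenyl]-8-{(2S,4S)-7-(benzyloxy)-2-[4-(benzyloxy)phenyl]chroman-4-yl}-3-[(tert-butyldimethylsilyl)oxy]chromane | c1ccccc1COc1ccc([C@@H]2C[C@H](c3c(OCc4ccccc4)cc(OCc4ccccc4)c4c3O[C@H](c3ccc(OCc5ccccc5)cc3)[C@H](O[Si](C)(C)C(C)(C)C)C4)c3ccc(OCc4ccccc4)cc3O2)cc1 | intermediate
20 | (2R,3R)-5,7-bis(benzyloxy)-2-[4-(benzyloxy)phenyl]-8-{(2S,4S)-7-(benzyloxy)-2-[4-(benzyloxy)phenyl]chroman-4-yl}chroman-3-ol | c1ccccc1COc1ccc([C@@H]2C[C@H](c3c(OCc4ccccc4)cc(OCc4ccccc4)c4c3O[C@H](c3ccc(OCc5ccccc5)cc3)[C@H](O)C4)c3ccc(OCc4ccccc4)cc3O2)cc1 | intermediate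
21 | (2R,3R)-8-[(2S,4S)-7-hydroxy-2-(4-hydroxyphenyl)chroman-4-yl]-2-(4-hydroxyphenyl)chromane-3,5,7-triol | Oc1ccc([C@@H]2C[C@H](c3c(O)cc(O)c4c3O[C@H](c3ccc(O)cc3)[C@H](O)C4)c3ccc(O)cc3O2)cc1 | target

**Step count**
Total: 12 steps. Longest linear sequence: 9 steps (1, 2, 4, 5, 6, 9, 10, 11, 12).

**Steps most likely to fail**

Step 4. The ion pair may discriminate the two faces of the oxocarbenium ion poorly, because the cation offers the chiral anion no hydrogen‑bond handle. The acetal may also ionise toward the aryloxide, or the new C4–OSi bond may re‑ionise under the silyl Lewis acid. The fallback sets out from 5 (with 7) and gives up asymmetric catalysis for a racemic run and a resolution. Achiral promotion with TMSOTf (10 mol%, CH2Cl2, −78 °C), the established Lewis‑acid manifold for acetal–enol silane coupling and oxa‑Povarov ring closure, should give the racemic all‑cis cycloadduct F1. The conditions of step 5 should then give the racemic silyl ether F2, whose enantiomers are separated by preparative chromatography on a chiral stationary phase. The (2R,3R) enantiomer is 10, where the route is rejoined.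

Step 9. The aryl‑metal may deprotonate the flavanone, which then opens by retro‑oxa‑Michael reaction to the chalcone and loses the C2 configuration. Addition may also stall because the nucleophile carries two ortho substituents. The fallback sets out from 15 and 11 and replaces carbonyl addition by cross‑coupling. Treatment of 15 with Tf2O and 2,6‑di‑tert‑butyl‑4‑methylpyridine (CH2Cl2, 0 °C) gives the enol triflate (2S)-7-(benzyloxy)-2-[4-(benzyloxy)phenyl]-2H-chromen-4-yl trifluoromethanesulfonate F3. Aryllithium 16, made again from 11 with t‑BuLi, is transmetalated with ZnCl2 to the arylzinc chloride F4. Negishi coupling of F3 and F4 (Pd2(dba)3, SPhos, THF, 40 °C, light excluded) should give the 4‑aryl‑flav‑3‑ene F5. Under the conditions of step 10, protonation of F5 at C3 generates the same C4 cation as from 18, and hydride capture leads to 19, where the route is rejoined.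

Step 10. Hydride capture by the C4 cation may show poor facial selectivity, and the acid may cleave the benzylic O1–C2 ether bonds (ring opening, epimerisation at C2). The fallback sets out from 18 and replaces cationic hydride transfer by surface hydrogenation. TBAF removes the silyl group to give the diol F6, and mild acid‑catalysed dehydration (PPTS, toluene, 50 °C) of its tertiary, doubly benzylic hydroxyl gives the flav‑3‑ene F7. Hydrogenation over Pd(OH)2/C should add hydrogen to the C3=C4 bond from the face opposite the 2‑aryl group, which places the lower unit cis, and cleave the benzyl ethers in the same operation. This arrives directly at 21.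

**Further compounds**
F1 | step 4 | racemic all‑cis 5,7-bis(benzyloxy)-2-[4-(benzyloxy)phenyl]-3,4-bis[(tert-butyldimethylsilyl)oxy]chromane (both enantiomers) | c1c(OCc3ccccc3)cc(OCc3ccccc3)c2c1O[C@H](c1ccc(OCc3ccccc3)cc1)[C@H](O[Si](C)(C)C(C)(C)C)[C@@H]2O[Si](C)(C)C(C)(C)C.c1c(OCc3ccccc3)cc(OCc3ccccc3)c2c1O[C@@H](c1ccc(OCc3ccccc3)cc1)[C@@H](O[Si](C)(C)C(C)(C)C)[C@H]2O[Si](C)(C)C(C)(C)C
F2 | step 4 | racemic 2,3‑cis 5,7-bis(benzyloxy)-2-[4-(benzyloxy)phenyl]-3-[(tert-butyldimethylsilyl)oxy]chromane (both enantiomers) | c1c(OCc3ccccc3)cc(OCc3ccccc3)c2c1O[C@H](c1ccc(OCc3ccccc3)cc1)[C@H](O[Si](C)(C)C(C)(C)C)C2.c1c(OCc3ccccc3)cc(OCc3ccccc3)c2c1O[C@@H](c1ccc(OCc3ccccc3)cc1)[C@@H](O[Si](C)(C)C(C)(C)C)C2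
F3 | step 9 | (2S)-7-(benzyloxy)-2-[4-(benzyloxy)phenyl]-2H-chromen-4-yl trifluoromethanesulfonate | O=S(=O)(OC1=C[C@@H](c2ccc(OCc3ccccc3)cc2)Oc2cc(OCc3ccccc3)ccc12)C(F)(F)F
F4 | step 9 | 8-(chlorozincio) derivative of 10 | Cl[Zn]c1c(OCc3ccccc3)cc(OCc3ccccc3)c2c1O[C@H](c1ccc(OCc3ccccc3)cc1)[C@H](O[Si](C)(C)C(C)(C)C)C2
F5 | step 9 | (2R,3R)-5,7-bis(benzyloxy)-2-[4-(benzyloxy)phenyl]-8-{(2S)-7-(benzyloxy)-2-[4-(benzyloxy)phenyl]-2H-chromen-4-yl}-3-[(tert-butyldimethylsilyl)oxy]chromane | c1ccccc1COc1ccc([C@@H]2C=C(c3c(OCc4ccccc4)cc(OCc4ccccc4)c4c3O[C@H](c3ccc(OCc5ccccc5)cc3)[C@H](O[Si](C)(C)C(C)(C)C)C4)c3ccc(OCc4ccccc4)cc3O2)cc1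
F6 | step 10 | (2S)-7-(benzyloxy)-2-[4-(benzyloxy)phenyl]-4-{(2R,3R)-5,7-bis(benzyloxy)-2-[4-(benzyloxy)phenyl]-3-hydroxychroman-8-yl}chroman-4-ol (either C4 epimer) | c1ccccc1COc1ccc([C@@H]2CC(O)(c3c(OCc4ccccc4)cc(OCc4ccccc4)c4c3O[C@H](c3ccc(OCc5ccccc5)cc3)[C@H](O)C4)c3ccc(OCc4ccccc4)cc3O2)cc1
F7 | step 10 | (2R,3R)-5,7-bis(benzyloxy)-2-[4-(benzyloxy)phenyl]-8-{(2S)-7-(benzyloxy)-2-[4-(benzyloxy)phenyl]-2H-chromen-4-yl}chroman-3-ol | c1ccccc1COc1ccc([C@@H]2C=C(c3c(OCc4ccccc4)cc(OCc4ccccc4)c4c3O[C@H](c3ccc(OCc5ccccc5)cc3)[C@H](O)C4)c3ccc(OCc4ccccc4)cc3O2)cc1
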